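**Retrosynthetic overview** (labdane numbering)
- Target 22 ⇐ diol 20 (orthoester-directed acetylation of the secondary OH) ⇐ aldehyde 17 (proline α-aminoxylation sets C14) ⇐ enal 16 (organocatalytic transfer hydrogenation sets C13).
- 16 ⇐ methyl ketone 13 (formyl olefination) ⇐ butenyl decalin 12 (Wacker oxidation).
- 12 ⇐ acyclic fluoro allylsilane 11 by one catalytic asymmetric cation–olefin bicyclization. Fluoride abstraction by a silylated chiral IDPi starts it; ring A closes first (C4–C5), then ring B (C9–C10); the allylsilane leaves the exocyclic C8=C17 alkene. This sets C5, C9 and C10.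
- 11 ⇐ enyne 7 + Me3SiCH2MgCl + 4-iodobut-1-ene (syn-carbocupration/alkylation fixes the allylsilane geometry); 7 ⇐ geranyl acetate (HF addition, bromination, propargylation).

Assumption: 1, 5, 8, 9 and 14 are bought; the (S,S)-IDPi is assumed to give the 5S,9S,10S series (by analogy with hydroxyl-terminated IDPi cyclizations), and the (R,R)-catalyst is used if a first run shows the mirror series.

**Step 1**
Reactants: 1 geranyl acetate
Product: 2 (2E)-7-fluoro-3,7-dimethyloct-2-en-1-yl acetate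
Conditions: HF·pyridine (70% HF), THF, 0 °C
Reagents that add atoms: hydrogen fluoride, `F`
Why: Markovnikov hydrofluorination of the electron-rich distal alkene (the allylic acetate deactivates C2=C3) installs the tertiary C–F bond that later serves as the cation precursor.

**Step 2**
Reactants: 2 (2E)-7-fluoro-3,7-dimethyloct-2-en-1-yl acetate
Product: 3 (2E)-7-fluoro-3,7-dimethyloct-2-en-1-ol
Conditions: K2CO3 (0.2 equiv), MeOH, rt
Reagents that add atoms: none
Why: Base-catalysed transesterification removes the acetate; the tertiary fluoride is inert to methoxide at rt.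

**Step 3**
Reactants: 3 (2E)-7-fluoro-3,7-dimethyloct-2-en-1-ol
Product: 4 (2E)-1-bromo-7-fluoro-3,7-dimethyloct-2-ene
Conditions: CBr4, PPh3, CH2Cl2, 0 °C
Reagents that add atoms: tetrabromomethane, `BrC(Br)(Br)Br`
Why: Appel bromination of the primary allylic alcohol under neutral conditions, without allylic transposition or loss of the E geometry.

**Step 4**
Reactants: 4 (2E)-1-bromo-7-fluoro-3,7-dimethyloct-2-ene; 5 trimethyl(prop-1-yn-1-yl)silane
Product: 7 (5E)-10-fluoro-6,10-dimethylundec-5-en-1-yne, via silylated enyne 6 (not isolated)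
Conditions: 5, n-BuLi, THF, −78 → −20 °C; 4, −78 → 0 °C; then K2CO3, MeOH, rt
Reagents that add atoms: none
Why: SN2 alkylation of the propargylic lithium reagent at the primary allylic bromide, then methanolysis of the alkynyl C–Si bond in the same flask.

**Step 5**
Reactants: 7 (5E)-10-fluoro-6,10-dimethylundec-5-en-1-yne; 8 [(trimethylsilyl)methyl]magnesium chloride; 9 4-iodobut-1-ene
Product: 11 trimethyl{(2Z)-2-[(3E)-8-fluoro-4,8-dimethylnon-3-en-1-yl]hepta-2,6-dien-1-yl}silane, via vinylcopper 10 (not isolated)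
Conditions: 8, CuBr·SMe2 (1.1 equiv), Et2O/Me2S, −40 °C; 7, −40 → 0 °C; then 9, P(OEt)3, HMPA, THF, −30 °C → rt
Reagents that add atoms: none
Why: Normant syn-carbocupration puts Me3SiCH2 on the internal and copper on the terminal alkyne carbon on the same side, and alkylation of the vinylcopper goes with retention, so the butenyl chain is cis to CH2SiMe3 (2Z), the geometry the chair fold needs for an equatorial C9 chain.

**Step 6**
Reactants: 11 trimethyl{(2Z)-2-[(3E)-8-fluoro-4,8-dimethylnon-3-en-1-yl]hepta-2,6-dien-1-yl}silane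
Product: 12 (4aS,5S,8aS)-5-(but-3-en-1-yl)-1,1,4a-trimethyl-6-methylidenedecahydronaphthalene
Conditions: (S,S)-IDPi acid {[(S)-3,3′-Ar2-BINOL-diyl]P(=NSO2CF3)}2NH, Ar = 9,9-dimethylfluoren-2-yl (5 mol%), methallyl-SiMe3 (8 mol%, silylates the catalyst), toluene/methylcyclohexane 1:1 (0.02 M), −78 → −60 °C
Reagents that add atoms: none
Why: Proposed new method: an enantioselective cation–olefin bicyclization started by fluoride abstraction and ended by an allylsilane under silylium/chiral-counteranion catalysis. The N-silylated IDPi (a fluorophilic Lewis acid with no acidic proton) takes the tertiary fluoride as Me3SiF and leaves the C4 cation paired with the confined chiral anion. The (E)-C5=C10 alkene and then the (Z)-allylsilane add in a chair–chair array, which gives the trans-decalin with the C9 chain equatorial, and the anion pocket selects the fold that leads to 5S,9S,10S. Loss of Me3Si+ from the β-silyl C8 cation gives only the exocyclic C8=C17 alkene and re-silylates the anion, so silylium carries the chain and no proton or halonium initiator, which would attack the allylsilane first, is ever present. The closest known reaction types are IDPi Brønsted-acid polyene cyclization (homofarnesol to ambrox type), silylium-IDPi Hosomi–Sakurai allylation, and Lewis-acid coupling of tertiary alkyl halides with allylsilanes.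

**Step 7**
Reactants: 12 (4aS,5S,8aS)-5-(but-3-en-1-yl)-1,1,4a-trimethyl-6-methylidenedecahydronaphthalene
Product: 13 4-[(1S,4aS,8aS)-5,5,8a-trimethyl-2-methylidenedecahydronaphthalen-1-yl]butan-2-one
Conditions: PdCl2 (10 mol%), CuCl (1 equiv), O2 (1 atm), DMF/H2O 7:1, rt
Reagents that add atoms: water, `O`
Why: Tsuji–Wacker oxidation converts only the monosubstituted alkene to the methyl ketone; the hindered 1,1-disubstituted exocyclic alkene is not a Wacker substrate.

**Step 8**
Reactants: 13 4-[(1S,4aS,8aS)-5,5,8a-trimethyl-2-methylidenedecahydronaphthalen-1-yl]butan-2-one; 14 (Z)-1-bromo-2-ethoxyethene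
Product: 16 3-methyl-5-[(1S,4aS,8aS)-5,5,8a-trimethyl-2-methylidenedecahydronaphthalen-1-yl]pent-2-enal (2E/2Z mixture), via ethoxyvinyl carbinol 15 (not isolated)
Conditions: 14, t-BuLi (2 equiv), Et2O, −78 °C; 13, −78 → 0 °C; then 1 M aq. HCl, THF, 0 °C
Reagents that add atoms: water, `O`
Why: Formyl olefination by 1,2-addition of 2-ethoxyvinyllithium followed by mild acid-induced allylic transposition and enol ether hydrolysis; the E/Z ratio does not matter for step 9.

**Step 9**
Reactants: 16 3-methyl-5-[(1S,4aS,8aS)-5,5,8a-trimethyl-2-methylidenedecahydronaphthalen-1-yl]pent-2-enal (2E/2Z mixture)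
Product: 17 (3R)-3-methyl-5-[(1S,4aS,8aS)-5,5,8a-trimethyl-2-methylidenedecahydronaphthalen-1-yl]pentanal
Conditions: (R)-2-tert-butyl-3-methylimidazolidin-4-one·CCl3CO2H (20 mol%), Hantzsch ester (1.2 equiv), CHCl3, −30 °C
Reagents that add atoms: none
Why: Iminium-catalysed transfer hydrogenation is E/Z-convergent and the catalyst sets C13 as R, independent of the remote ring stereocentres. The (R)-catalyst is the one that gives (S)-3-phenylbutanal from β-methylcinnamaldehyde, and the same facial sense is 13R here because the CIP ranking of the large group changes.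

**Step 10**
Reactants: 17 (3R)-3-methyl-5-[(1S,4aS,8aS)-5,5,8a-trimethyl-2-methylidenedecahydronaphthalen-1-yl]pentanal
Product: 20 (2R,3R)-3-methyl-5-[(1S,4aS,8aS)-5,5,8a-trimethyl-2-methylidenedecahydronaphthalen-1-yl]pentane-1,2-diol, via anilinooxy aldehyde 18 (not isolated), via anilinooxy alcohol 19 (not isolated)
Conditions: L-proline (20 mol%), PhNO (1.1 equiv), CHCl3, 4 °C; then NaBH4, EtOH, 0 °C; then AcOH, Zn dust, rt
Reagents that add atoms: nitrosobenzene, `O=Nc1ccccc1`
Why: Proline enamine α-aminoxylation (O-selective nitroso aldol) sets C14 as R under catalyst control; reduction in situ prevents epimerisation, Zn cleaves the N–O bond, and the diol is the point at which minor diastereomers are removed.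

**Step 11**
Reactants: 20 (2R,3R)-3-methyl-5-[(1S,4aS,8aS)-5,5,8a-trimethyl-2-methylidenedecahydronaphthalen-1-yl]pentane-1,2-diol
Product: 22 (2R,3R)-1-hydroxy-3-methyl-5-[(1S,4aS,8aS)-5,5,8a-trimethyl-2-methylidenedecahydronaphthalen-1-yl]pentan-2-yl acetate, via cyclic orthoester 21 (not isolated)
Conditions: MeC(OMe)3 (1.5 equiv), pyridinium p-toluenesulfonate (5 mol%), CH2Cl2, rt; then AcOH/H2O 4:1, rt
Reagents that add atoms: trimethyl orthoacetate, `COC(C)(OC)OC`; water, `O`
Why: Cyclic orthoester formation and kinetic hydrolysis open the hemiorthoester at the less hindered primary oxygen, leaving the acetate on the secondary C14 oxygen without touching either stereocentre; work-up and chromatography are kept base-free to avoid acyl migration.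

**Compound list**
1 | geranyl acetate, (2E)-3,7-dimethylocta-2,6-dien-1-yl acetate | `CC(C)=CCC/C(C)=C/COC(C)=O` | starting material
2 | (2E)-7-fluoro-3,7-dimethyloct-2-en-1-yl acetate | `CC(C)(F)CCC/C(C)=C/COC(C)=O` | intermediate
3 | (2E)-7-fluoro-3,7-dimethyloct-2-en-1-ol | `CC(C)(F)CCC/C(C)=C/CO` | intermediate
4 | (2E)-1-bromo-7-fluoro-3,7-dimethyloct-2-ene | `CC(C)(F)CCC/C(C)=C/CBr` | intermediate
5 | trimethyl(prop-1-yn-1-yl)silane | `CC#C[Si](C)(C)C` | starting material
6 | [(5E)-10-fluoro-6,10-dimethylundec-5-en-1-yn-1-yl]trimethylsilane | `CC(C)(F)CCC/C(C)=C/CCC#C[Si](C)(C)C` | intermediate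
7 | (5E)-10-fluoro-6,10-dimethylundec-5-en-1-yne | `CC(C)(F)CCC/C(C)=C/CCC#C` | intermediate
8 | [(trimethylsilyl)methyl]magnesium chloride | `C[Si](C)(C)C[Mg]Cl` | starting material
9 | 4-iodobut-1-ene | `C=CCCI` | starting material
10 | {(1Z,5E)-10-fluoro-6,10-dimethyl-2-[(trimethylsilyl)methyl]undeca-1,5-dien-1-yl}copper (MgBrCl complex) | `CC(C)(F)CCC/C(C)=C/CC/C(C[Si](C)(C)C)=C/[Cu]` | intermediate
11 | trimethyl{(2Z)-2-[(3E)-8-fluoro-4,8-dimethylnon-3-en-1-yl]hepta-2,6-dien-1-yl}silane | `CC(C)(F)CCC/C(C)=C/CC/C(C[Si](C)(C)C)=C/CCC=C` | intermediate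
12 | (4aS,5S,8aS)-5-(but-3-en-1-yl)-1,1,4a-trimethyl-6-methylidenedecahydronaphthalene | `C=C1CC[C@H]2C(C)(C)CCC[C@]2(C)[C@H]1CCC=C` | intermediate
13 | 4-[(1S,4aS,8aS)-5,5,8a-trimethyl-2-methylidenedecahydronaphthalen-1-yl]butan-2-one | `C=C1CC[C@H]2C(C)(C)CCC[C@]2(C)[C@H]1CCC(C)=O` | intermediate
14 | (Z)-1-bromo-2-ethoxyethene | `CCO/C=C\Br` | starting material
15 | (1Z)-1-ethoxy-3-methyl-5-[(1S,4aS,8aS)-5,5,8a-trimethyl-2-methylidenedecahydronaphthalen-1-yl]pent-1-en-3-ol (lithium alkoxide, both C3 epimers) | `C=C1CC[C@H]2C(C)(C)CCC[C@]2(C)[C@H]1CCC(C)(O)/C=C\OCC` | intermediate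
16 | 3-methyl-5-[(1S,4aS,8aS)-5,5,8a-trimethyl-2-methylidenedecahydronaphthalen-1-yl]pent-2-enal (2E shown, 2Z also present) | `C=C1CC[C@H]2C(C)(C)CCC[C@]2(C)[C@H]1CC/C(C)=C/C=O` | intermediate
17 | (3R)-3-methyl-5-[(1S,4aS,8aS)-5,5,8a-trimethyl-2-methylidenedecahydronaphthalen-1-yl]pentanal | `C=C1CC[C@H]2C(C)(C)CCC[C@]2(C)[C@H]1CC[C@@H](C)CC=O` | intermediate
18 | (2R,3R)-3-methyl-2-[(phenylamino)oxy]-5-[(1S,4aS,8aS)-5,5,8a-trimethyl-2-methylidenedecahydronaphthalen-1-yl]pentanal | `C=C1CC[C@H]2C(C)(C)CCC[C@]2(C)[C@H]1CC[C@@H](C)[C@H](C=O)ONc1ccccc1` | intermediate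
19 | (2R,3R)-3-methyl-2-[(phenylamino)oxy]-5-[(1S,4aS,8aS)-5,5,8a-trimethyl-2-methylidenedecahydronaphthalen-1-yl]pentan-1-ol | `C=C1CC[C@H]2C(C)(C)CCC[C@]2(C)[C@H]1CC[C@@H](C)[C@H](CO)ONc1ccccc1` | intermediate
20 | (2R,3R)-3-methyl-5-[(1S,4aS,8aS)-5,5,8a-trimethyl-2-methylidenedecahydronaphthalen-1-yl]pentane-1,2-diol | `C=C1CC[C@H]2C(C)(C)CCC[C@]2(C)[C@H]1CC[C@@H](C)[C@H](CO)O` | intermediate
21 | (4R)-2-methoxy-2-methyl-4-{(2R)-4-[(1S,4aS,8aS)-5,5,8a-trimethyl-2-methylidenedecahydronaphthalen-1-yl]butan-2-yl}-1,3-dioxolane (both C2 epimers) | `C=C1CC[C@H]2C(C)(C)CCC[C@]2(C)[C@H]1CC[C@@H](C)[C@@H]1COC(C)(OC)O1` | intermediate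
22 | (2R,3R)-1-hydroxy-3-methyl-5-[(1S,4aS,8aS)-5,5,8a-trimethyl-2-methylidenedecahydronaphthalen-1-yl]pentan-2-yl acetate, (13R,14R)-15-hydroxylabd-8(17)-en-14-yl acetate | `C=C1CC[C@H]2C(C)(C)CCC[C@]2(C)[C@H]1CC[C@@H](C)[C@H](CO)OC(C)=O` | target

**Step count**
Total steps: 11. Longest linear sequence: 11 (1 → 22).

**Steps most likely to fail**

1. The alkylation in step 5. A vinylcopper reacts sluggishly with an unactivated primary iodide, and the tertiary fluoride must survive the magnesium salts. The fallback sets out from 7 and returns at 11. The carbocupration is kept, but vinylcopper 10 is quenched with I2 at −40 °C to give (1Z,5E)-10-fluoro-1-iodo-6,10-dimethyl-2-[(trimethylsilyl)methyl]undeca-1,5-diene F1. Zinc insertion into 9 (Zn dust, THF) gives but-3-en-1-ylzinc iodide F2. Negishi coupling of F1 and F2 with Pd(dppf)Cl2 (5 mol%) in THF at rt forms the C9–C11 bond with retention and gives 11.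

2. The new bicyclization in step 6. The risks are proton loss from the C4 cation (which would release acid and destroy the allylsilane), incomplete ring B closure, and insufficient enantiocontrol over an all-hydrocarbon ion pair. The fallback uses known chemistry only; it sets out from 1 and returns at 12.
   - Shi epoxidation of 1 (enantiomer of the Shi ketone made from L-sorbose, KHSO5, K2CO3, MeCN/dimethoxymethane/H2O, 0 °C) at the distal alkene gives (2E)-5-[(2S)-3,3-dimethyloxiran-2-yl]-3-methylpent-2-en-1-yl acetate F3.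
   - K2CO3/MeOH gives (2E)-5-[(2S)-3,3-dimethyloxiran-2-yl]-3-methylpent-2-en-1-ol F4.
   - CBr4/PPh3 gives (3S)-3-[(3E)-5-bromo-3-methylpent-3-en-1-yl]-2,2-dimethyloxirane F5.
   - Lithiated 5, then K2CO3/MeOH, gives trimethyl{(5E)-6-methyl-8-[(2S)-3,3-dimethyloxiran-2-yl]oct-5-en-1-yn-1-yl}silane F6 and then (2S)-3,3-dimethyl-2-[(3E)-3-methyloct-3-en-7-yn-1-yl]oxirane F7.
   - Carbocupration with 8/CuBr·SMe2 at −25 °C gives {(1Z,5E)-6-methyl-8-[(2S)-3,3-dimethyloxiran-2-yl]-2-[(trimethylsilyl)methyl]octa-1,5-dien-1-yl}copper F8, and alkylation with 9 gives trimethyl{(2Z)-2-{(3E)-4-methyl-6-[(2S)-3,3-dimethyloxiran-2-yl]hex-3-en-1-yl}hepta-2,6-dien-1-yl}silane F9.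
   - The known epoxide-initiated, allylsilane-terminated bicyclization (MeAlCl2, CH2Cl2, −78 °C) relays the epoxide configuration to C5, C9 and C10 and gives (2S,4aR,5S,8aR)-5-(but-3-en-1-yl)-1,1,4a-trimethyl-6-methylidenedecahydronaphthalen-2-ol F10.
   - NaH, CS2, MeI gives O-[(2S,4aR,5S,8aR)-5-(but-3-en-1-yl)-1,1,4a-trimethyl-6-methylidenedecahydronaphthalen-2-yl] S-methyl carbonodithioate F11, and Barton–McCombie reduction (Bu3SnH, azobisisobutyronitrile, toluene, 80 °C) removes the C3 oxygen and gives 12.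

3. The monoacetylation in step 11. The regioselectivity of orthoester opening may be incomplete, and the secondary acetate can migrate to the primary oxygen. The fallback sets out from 20 and returns at 22. TBSCl/imidazole (CH2Cl2, 0 °C) silylates only the primary hydroxyl and gives (2R,3R)-1-{[tert-butyl(dimethyl)silyl]oxy}-3-methyl-5-[(1S,4aS,8aS)-5,5,8a-trimethyl-2-methylidenedecahydronaphthalen-1-yl]pentan-2-ol F12. Ac2O/pyridine/4-(dimethylamino)pyridine gives (2R,3R)-1-{[tert-butyl(dimethyl)silyl]oxy}-3-methyl-5-[(1S,4aS,8aS)-5,5,8a-trimethyl-2-methylidenedecahydronaphthalen-1-yl]pentan-2-yl acetate F13. HF·pyridine in THF/pyridine at 0 °C removes the silyl group under non-basic conditions and gives 22.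

**Further compounds**
F1 | step 5 | (1Z,5E)-10-fluoro-1-iodo-6,10-dimethyl-2-[(trimethylsilyl)methyl]undeca-1,5-diene | `CC(C)(F)CCC/C(C)=C/CC/C(C[Si](C)(C)C)=C/I`
F2 | step 5 | but-3-en-1-ylzinc iodide | `C=CCC[Zn]I`
F3 | step 6 | (2E)-5-[(2S)-3,3-dimethyloxiran-2-yl]-3-methylpent-2-en-1-yl acetate | `CC1(C)O[C@H]1CC/C(C)=C/COC(C)=O`
F4 | step 6 | (2E)-5-[(2S)-3,3-dimethyloxiran-2-yl]-3-methylpent-2-en-1-ol | `CC1(C)O[C@H]1CC/C(C)=C/CO`
F5 | step 6 | (3S)-3-[(3E)-5-bromo-3-methylpent-3-en-1-yl]-2,2-dimethyloxirane | `CC1(C)O[C@H]1CC/C(C)=C/CBr`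
F6 | step 6 | trimethyl{(5E)-6-methyl-8-[(2S)-3,3-dimethyloxiran-2-yl]oct-5-en-1-yn-1-yl}silane | `CC1(C)O[C@H]1CC/C(C)=C/CCC#C[Si](C)(C)C`
F7 | step 6 | (2S)-3,3-dimethyl-2-[(3E)-3-methyloct-3-en-7-yn-1-yl]oxirane | `CC1(C)O[C@H]1CC/C(C)=C/CCC#C`
F8 | step 6 | {(1Z,5E)-6-methyl-8-[(2S)-3,3-dimethyloxiran-2-yl]-2-[(trimethylsilyl)methyl]octa-1,5-dien-1-yl}copper | `CC1(C)O[C@H]1CC/C(C)=C/CC/C(C[Si](C)(C)C)=C/[Cu]`
F9 | step 6 | trimethyl{(2Z)-2-{(3E)-4-methyl-6-[(2S)-3,3-dimethyloxiran-2-yl]hex-3-en-1-yl}hepta-2,6-dien-1-yl}silane | `CC1(C)O[C@H]1CC/C(C)=C/CC/C(C[Si](C)(C)C)=C/CCC=C`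
F10 | step 6 | (2S,4aR,5S,8aR)-5-(but-3-en-1-yl)-1,1,4a-trimethyl-6-methylidenedecahydronaphthalen-2-ol | `C=C1CC[C@H]2C(C)(C)[C@@H](O)CC[C@]2(C)[C@H]1CCC=C`
F11 | step 6 | O-[(2S,4aR,5S,8aR)-5-(but-3-en-1-yl)-1,1,4a-trimethyl-6-methylidenedecahydronaphthalen-2-yl] S-methyl carbonodithioate | `C=C1CC[C@H]2C(C)(C)[C@@H](OC(=S)SC)CC[C@]2(C)[C@H]1CCC=C`
F12 | step 11 | (2R,3R)-1-{[tert-butyl(dimethyl)silyl]oxy}-3-methyl-5-[(1S,4aS,8aS)-5,5,8a-trimethyl-2-methylidenedecahydronaphthalen-1-yl]pentan-2-ol | `C=C1CC[C@H]2C(C)(C)CCC[C@]2(C)[C@H]1CC[C@@H](C)[C@H](CO[Si](C)(C)C(C)(C)C)O`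
F13 | step 11 | (2R,3R)-1-{[tert-butyl(dimethyl)silyl]oxy}-3-methyl-5-[(1S,4aS,8aS)-5,5,8a-trimethyl-2-methylidenedecahydronaphthalen-1-yl]pentan-2-yl acetate | `C=C1CC[C@H]2C(C)(C)CCC[C@]2(C)[C@H]1CC[C@@H](C)[C@H](CO[Si](C)(C)C(C)(C)C)OC(C)=O`
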